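**Retrosynthetic overview**

1. Feature: with indane numbering (C1 carries the 4-hydroxyphenyl ring ArA, C2 the resorcinol ring ArB, C3 the carbinol carbon Cα), the fused benzene ring C3a–C4–C5–C6–C7–C7a has OH on C5 and C7, meta to each other with C7 next to fusion carbon C7a. A vinylketene/ynol ether benzannulation delivers exactly this pattern, so this ring is built last.
2. Disconnection of C4–C5, C6–C7 and C7–C7a: photochemical Wolff/benzannulation of the all-trans cyclopentenyl diazoketone 21 with (triisopropylsilyloxy)ethyne 5, then global desilylation.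
3. Diazoketone 21 from methyl enone 18 by detrifluoroacetylative diazo transfer (diazomethane would add to a conjugated acid chloride); 18 from enol triflate 16 by Stille coupling.
4. The cyclopentene comes from (R)-4-silyloxycyclopentenone 6, not from a phosphine-catalysed allenoate/chalcone [3+2], whose α-mode would put the aroyl group rather than ArB on the middle carbon. ArB conjugate addition/aldol sets C2, C3 and Cα; β-elimination of the ring silyloxy group follows; ArA conjugate addition/enolate triflation sets C1.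
5. Ring order: cyclopentane (bought as 6) first, benzene ring last; the three aryl rings enter intact.

Key step: step 9

Assumption: (R)-4-(tert-butyldimethylsilyloxy)cyclopent-2-en-1-one, ethynylmagnesium bromide solution, (4-bromophenoxy)(tert-butyl)dimethylsilane and 4-(tert-butyldimethylsilyloxy)benzaldehyde are taken as catalogue items. TBS = tert-butyldimethylsilyl, TIPS = triisopropylsilyl; "t" after a locant means target (indane) numbering.

**Step 1**
Reactants: 1 5-bromobenzene-1,3-diol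
Product: 2 1-bromo-3,5-bis(TBSO)benzene
Conditions: TBSCl, imidazole, DMF, rt
Reagents that add atoms: tert-butyldimethylsilyl chloride, CC(C)(C)[Si](C)(C)Cl
Why: Imidazole-promoted silylation of phenols (Corey protocol) should protect both hydroxyl groups.

**Step 2**
Reactants: 3 ethynylmagnesium bromide
Product: 5 (triisopropylsilyloxy)ethyne, via bromomagnesium ethynolate 4 (not isolated)
Conditions: t-BuOOH, LiHMDS, THF, −78 °C; add 3, −78 → 0 °C; TIPSOTf, −78 → 0 °C; distil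
Reagents that add atoms: tert-butyl hydroperoxide, CC(C)(C)OO; triisopropylsilyl trifluoromethanesulfonate, CC(C)[Si](C(C)C)(C(C)C)OS(=O)(=O)C(F)(F)F
Why: Electrophilic oxygenation of a metal acetylide by lithium tert-butyl peroxide should give the ynolate, which the bulky silyl triflate silylates on oxygen (acetylide oxidation/ynolate O-silylation route to siloxyalkynes).

**Step 3**
Reactants: 6 (R)-4-(TBSO)cyclopent-2-en-1-one; 2 1-bromo-3,5-bis(TBSO)benzene; 7 4-(TBSO)benzaldehyde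
Product: 10 (2S,3S,4R)-3-[3,5-bis(TBSO)phenyl]-4-(TBSO)-2-[(R)-hydroxy(4-TBSO-phenyl)methyl]cyclopentan-1-one, via aryl Grignard reagent 8 (not isolated), via bromomagnesium enolate 9 (not isolated)
Conditions: 2, Mg, THF, 50 °C; CuBr·SMe2 (10 mol %), 6, THF, −78 °C; then 7, −78 °C; aq. NH4Cl
Reagents that add atoms: none
Why: In this three-component conjugate addition/aldol coupling the aryl copper species should add anti to the C4 silyloxy group (sets C2t), the regiodefined enolate should attack the aldehyde anti to the new aryl group (sets C3t), and the ring-fixed E(O)-enolate in a chelated Zimmerman–Traxler chair should give the anti aldol (sets Cα as R).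

**Step 4**
Reactants: 10
Product: 11 (2S,3S,4R)-3-[3,5-bis(TBSO)phenyl]-4-(TBSO)-2-[(R)-(TBSO)(4-TBSO-phenyl)methyl]cyclopentan-1-one
Conditions: TBSOTf, 2,6-lutidine, CH2Cl2, −78 → 0 °C
Reagents that add atoms: tert-butyldimethylsilyl trifluoromethanesulfonate, CC(C)(C)[Si](C)(C)OS(=O)(=O)C(F)(F)F
Why: Silyl triflate with a hindered, weak base should silylate the secondary benzylic alcohol without retro-aldol or β-elimination.

**Step 5**
Reactants: 11
Product: 12 (4S,5S)-4-[3,5-bis(TBSO)phenyl]-5-[(R)-(TBSO)(4-TBSO-phenyl)methyl]cyclopent-2-en-1-one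
Conditions: DBU, CH2Cl2, 0 °C, short contact
Reagents that add atoms: none
Why: E1cB β-elimination should start at the unhindered ring CH2 and expel the ring silanolate, while the methine flanked by two branched carbons is not deprotonated and the side-chain silyl ether stays; the carbinol ring carbon is given up after it has directed C2t.

**Step 6**
Reactants: 12; 13 (4-bromophenoxy)(tert-butyl)dimethylsilane
Product: 16 (3S,4S,5S)-4-[3,5-bis(TBSO)phenyl]-3-(4-TBSO-phenyl)-5-[(R)-(TBSO)(4-TBSO-phenyl)methyl]cyclopent-1-en-1-yl trifluoromethanesulfonate, via aryl Grignard reagent 14 (not isolated), via bromomagnesium enolate 15 (not isolated)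
Conditions: 13, Mg, THF; CuBr·SMe2 (10 mol %), 12, THF, −78 °C; then Comins' reagent, −78 → 0 °C; aq. NH4Cl
Reagents that add atoms: N-(5-chloropyridin-2-yl)-1,1,1-trifluoro-N-(trifluoromethylsulfonyl)methanesulfonamide (Comins' reagent), FC(F)(F)S(=O)(=O)N(c1ccc(Cl)cn1)S(=O)(=O)C(F)(F)F
Why: Copper-catalysed conjugate addition should occur anti to the adjacent C2t aryl group (sets C1t, all-trans), and O-triflation of the enolate formed fixes the double bond at C3a=C7a without any enolisation choice.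

**Step 7**
Reactants: 16
Product: 18 1-[(3R,4S,5R)-4-[3,5-bis(TBSO)phenyl]-3-(4-TBSO-phenyl)-5-[(R)-(TBSO)(4-TBSO-phenyl)methyl]cyclopent-1-en-1-yl]ethan-1-one, via 1-ethoxyvinyl diene 17 (not isolated)
Conditions: CH2=C(OEt)SnBu3, Pd(PPh3)4 (5 mol %), LiCl, THF, 65 °C; then 1 M HCl, THF, 0 °C
Reagents that add atoms: tributyl(1-ethoxyvinyl)stannane, CCCC[Sn](CCCC)(CCCC)C(=C)OCC; water, O
Why: Stille coupling of the enol triflate with the acetyl anion equivalent, then brief acid hydrolysis of the enol ether, should give the methyl enone with the aryl and alkyl silyl ethers intact.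

**Step 8**
Reactants: 18
Product: 21 2-diazo-1-[(3R,4S,5R)-4-[3,5-bis(TBSO)phenyl]-3-(4-TBSO-phenyl)-5-[(R)-(TBSO)(4-TBSO-phenyl)methyl]cyclopent-1-en-1-yl]ethan-1-one, via lithium enolate 19 (not isolated), via trifluoroacetyl diketone 20 (not isolated)
Conditions: LiHMDS, THF, −78 °C; CF3CO2CH2CF3, −78 °C; then MsN3, Et3N, H2O (1 equiv), MeCN, rt
Reagents that add atoms: methanesulfonyl azide, CS(=O)(=O)N=[N+]=[N-] (2,2,2-trifluoroethyl trifluoroacetate, FC(F)(F)COC(=O)C(F)(F)F, adds the CF3CO group to 20 only and it is lost again)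
Why: Detrifluoroacetylative diazo transfer: kinetic deprotonation of the methyl group, Claisen trifluoroacetylation, then diazo transfer with loss of the activating group should give the conjugated diazoketone without the pyrazoline formation that diazomethane causes with conjugated acid chlorides.

**Step 9**
Reactants: 21; 5 (triisopropylsilyloxy)ethyne
Product: 26 (1R,2S,3R)-2-[3,5-bis(TBSO)phenyl]-1-(4-TBSO-phenyl)-3-[(R)-(TBSO)(4-TBSO-phenyl)methyl]-5-(TIPSO)-2,3-dihydro-1H-inden-7-ol, via vinylketene 22 (not isolated), via siloxycyclobutenone 23 (not isolated), via dienylketene 24 (not isolated), via cyclohexadienone 25 (not isolated)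
Conditions: 5 (3 equiv), degassed ClCH2CH2Cl, hν (300 nm), rt; then 80 °C
Reagents that add atoms: none
Why: Irradiation expels N2 from 21 with Wolff shift of the cyclopentenyl group to give vinylketene 22; the nucleophilic unsubstituted carbon of ynol ether 5 adds to the ketene carbonyl carbon in a regioselective [2+2] (forming C6–C7 and C4–C5) to cyclobutenone 23, which opens by reversible 4π electrocyclic cleavage to dienylketene 24. The benzene ring is then closed by thermal 6π electrocyclisation of 24 (forming C7–C7a) to dienone 25, and enolisation gives the C7 phenol. This is the Danheiser benzannulation in its photochemical diazoketone variant with a siloxyalkyne, a known route to resorcinol monosilyl ethers. No stereocentre is created: the sp3 carbons of 23 and 25 are lost on aromatisation, and C1, C2, C3 and Cα lie outside the reacting π system and are in place before any electron-rich fused arene or benzylic cation can exist. The selectivity needed is the [2+2] regiochemistry, secured by ketene/ynol ether polarity (oxygenated alkyne carbon to the ketene α-carbon, hence OSi at C5 and OH at C7), together with ring closure ahead of hydrogen shifts, secured because the reversible ring opening feeds the Z-dienylketene into a fast electrocyclisation.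

**Step 10**
Reactants: 26
Product: 27 (1R,2S,3R)-2-(3,5-dihydroxyphenyl)-3-[(R)-hydroxy(4-hydroxyphenyl)methyl]-1-(4-hydroxyphenyl)-2,3-dihydro-1H-indene-5,7-diol (target)
Conditions: TBAF, AcOH (1:1, excess), THF, 0 °C → rt
Reagents that add atoms: none
Why: Fluoride should cleave all six Si–O bonds, and the acetic acid buffer keeps the phenoxide concentration low so that no quinone methide forms at Cα and its configuration is kept.

**Compound list**

1 | 5-bromobenzene-1,3-diol | Oc1cc(O)cc(Br)c1 | starting material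
2 | 1-bromo-3,5-bis(TBSO)benzene | CC(C)(C)[Si](C)(C)Oc1cc(Br)cc(O[Si](C)(C)C(C)(C)C)c1 | intermediate
3 | ethynylmagnesium bromide | C#C[Mg]Br | starting material
4 | bromomagnesium ethynolate | C#CO[Mg]Br | intermediate
5 | (triisopropylsilyloxy)ethyne | C#CO[Si](C(C)C)(C(C)C)C(C)C | intermediate
6 | (R)-4-(TBSO)cyclopent-2-en-1-one | O=C1C=C[C@H](O[Si](C)(C)C(C)(C)C)C1 | starting material
7 | 4-(TBSO)benzaldehyde | O=Cc1ccc(O[Si](C)(C)C(C)(C)C)cc1 | starting material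
8 | [3,5-bis(TBSO)phenyl]magnesium bromide | Br[Mg]c1cc(O[Si](C)(C)C(C)(C)C)cc(O[Si](C)(C)C(C)(C)C)c1 | intermediate
9 | bromomagnesium enolate of (3S,4R)-3-[3,5-bis(TBSO)phenyl]-4-(TBSO)cyclopentanone (trans) | Br[Mg]OC1=C[C@@H](c2cc(O[Si](C)(C)C(C)(C)C)cc(O[Si](C)(C)C(C)(C)C)c2)[C@H](O[Si](C)(C)C(C)(C)C)C1 | intermediate
10 | (2S,3S,4R)-3-[3,5-bis(TBSO)phenyl]-4-(TBSO)-2-[(R)-hydroxy(4-TBSO-phenyl)methyl]cyclopentan-1-one (all-trans, anti aldol) | O=C1C[C@@H](O[Si](C)(C)C(C)(C)C)[C@H](c2cc(O[Si](C)(C)C(C)(C)C)cc(O[Si](C)(C)C(C)(C)C)c2)[C@H]1[C@@H](O)c1ccc(O[Si](C)(C)C(C)(C)C)cc1 | intermediate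
11 | (2S,3S,4R)-3-[3,5-bis(TBSO)phenyl]-4-(TBSO)-2-[(R)-(TBSO)(4-TBSO-phenyl)methyl]cyclopentan-1-one | O=C1C[C@@H](O[Si](C)(C)C(C)(C)C)[C@H](c2cc(O[Si](C)(C)C(C)(C)C)cc(O[Si](C)(C)C(C)(C)C)c2)[C@H]1[C@@H](O[Si](C)(C)C(C)(C)C)c1ccc(O[Si](C)(C)C(C)(C)C)cc1 | intermediate
12 | (4S,5S)-4-[3,5-bis(TBSO)phenyl]-5-[(R)-(TBSO)(4-TBSO-phenyl)methyl]cyclopent-2-en-1-one (trans) | O=C1C=C[C@H](c2cc(O[Si](C)(C)C(C)(C)C)cc(O[Si](C)(C)C(C)(C)C)c2)[C@H]1[C@@H](O[Si](C)(C)C(C)(C)C)c1ccc(O[Si](C)(C)C(C)(C)C)cc1 | intermediate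
13 | (4-bromophenoxy)(tert-butyl)dimethylsilane | CC(C)(C)[Si](C)(C)Oc1ccc(Br)cc1 | starting material
14 | [4-(TBSO)phenyl]magnesium bromide | Br[Mg]c1ccc(O[Si](C)(C)C(C)(C)C)cc1 | intermediate
15 | bromomagnesium (3S,4S,5S)-cyclopent-1-en-1-olate carrying 3-(4-TBSO-phenyl), 4-[3,5-bis(TBSO)phenyl] and 5-[(R)-(TBSO)(4-TBSO-phenyl)methyl], all-trans | Br[Mg]OC1=C[C@@H](c2ccc(O[Si](C)(C)C(C)(C)C)cc2)[C@H](c2cc(O[Si](C)(C)C(C)(C)C)cc(O[Si](C)(C)C(C)(C)C)c2)[C@H]1[C@@H](O[Si](C)(C)C(C)(C)C)c1ccc(O[Si](C)(C)C(C)(C)C)cc1 | intermediate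
16 | (3S,4S,5S)-4-[3,5-bis(TBSO)phenyl]-3-(4-TBSO-phenyl)-5-[(R)-(TBSO)(4-TBSO-phenyl)methyl]cyclopent-1-en-1-yl trifluoromethanesulfonate | FC(F)(F)S(=O)(=O)OC1=C[C@@H](c2ccc(O[Si](C)(C)C(C)(C)C)cc2)[C@H](c2cc(O[Si](C)(C)C(C)(C)C)cc(O[Si](C)(C)C(C)(C)C)c2)[C@H]1[C@@H](O[Si](C)(C)C(C)(C)C)c1ccc(O[Si](C)(C)C(C)(C)C)cc1 | intermediate
17 | (3R,4S,5R)-1-(1-ethoxyvinyl)cyclopent-1-ene with the same three substituents | C=C(OCC)C1=C[C@@H](c2ccc(O[Si](C)(C)C(C)(C)C)cc2)[C@H](c2cc(O[Si](C)(C)C(C)(C)C)cc(O[Si](C)(C)C(C)(C)C)c2)[C@H]1[C@@H](O[Si](C)(C)C(C)(C)C)c1ccc(O[Si](C)(C)C(C)(C)C)cc1 | intermediate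
18 | 1-[(3R,4S,5R)-4-[3,5-bis(TBSO)phenyl]-3-(4-TBSO-phenyl)-5-[(R)-(TBSO)(4-TBSO-phenyl)methyl]cyclopent-1-en-1-yl]ethan-1-one | CC(=O)C1=C[C@@H](c2ccc(O[Si](C)(C)C(C)(C)C)cc2)[C@H](c2cc(O[Si](C)(C)C(C)(C)C)cc(O[Si](C)(C)C(C)(C)C)c2)[C@H]1[C@@H](O[Si](C)(C)C(C)(C)C)c1ccc(O[Si](C)(C)C(C)(C)C)cc1 | intermediate
19 | lithium enolate of 18 (deprotonated at the methyl group) | [Li]OC(=C)C1=C[C@@H](c2ccc(O[Si](C)(C)C(C)(C)C)cc2)[C@H](c2cc(O[Si](C)(C)C(C)(C)C)cc(O[Si](C)(C)C(C)(C)C)c2)[C@H]1[C@@H](O[Si](C)(C)C(C)(C)C)c1ccc(O[Si](C)(C)C(C)(C)C)cc1 | intermediate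
20 | 4,4,4-trifluoro-1-[(3R,4S,5R)-cyclopentenyl]butane-1,3-dione (trifluoroacetylated 18) | FC(F)(F)C(=O)CC(=O)C1=C[C@@H](c2ccc(O[Si](C)(C)C(C)(C)C)cc2)[C@H](c2cc(O[Si](C)(C)C(C)(C)C)cc(O[Si](C)(C)C(C)(C)C)c2)[C@H]1[C@@H](O[Si](C)(C)C(C)(C)C)c1ccc(O[Si](C)(C)C(C)(C)C)cc1 | intermediate
21 | 2-diazo-1-[(3R,4S,5R)-4-[3,5-bis(TBSO)phenyl]-3-(4-TBSO-phenyl)-5-[(R)-(TBSO)(4-TBSO-phenyl)methyl]cyclopent-1-en-1-yl]ethan-1-one | [N-]=[N+]=CC(=O)C1=C[C@@H](c2ccc(O[Si](C)(C)C(C)(C)C)cc2)[C@H](c2cc(O[Si](C)(C)C(C)(C)C)cc(O[Si](C)(C)C(C)(C)C)c2)[C@H]1[C@@H](O[Si](C)(C)C(C)(C)C)c1ccc(O[Si](C)(C)C(C)(C)C)cc1 | intermediate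
22 | 2-[(3R,4S,5R)-cyclopentenyl]ethen-1-one (vinylketene) | O=C=CC1=C[C@@H](c2ccc(O[Si](C)(C)C(C)(C)C)cc2)[C@H](c2cc(O[Si](C)(C)C(C)(C)C)cc(O[Si](C)(C)C(C)(C)C)c2)[C@H]1[C@@H](O[Si](C)(C)C(C)(C)C)c1ccc(O[Si](C)(C)C(C)(C)C)cc1 | intermediate
23 | 4-[(3R,4S,5R)-cyclopentenyl]-3-(TIPSO)cyclobut-2-en-1-one (C4 of the four-membered ring undefined) | O=C3C=C(O[Si](C(C)C)(C(C)C)C(C)C)C3C1=C[C@@H](c2ccc(O[Si](C)(C)C(C)(C)C)cc2)[C@H](c2cc(O[Si](C)(C)C(C)(C)C)cc(O[Si](C)(C)C(C)(C)C)c2)[C@H]1[C@@H](O[Si](C)(C)C(C)(C)C)c1ccc(O[Si](C)(C)C(C)(C)C)cc1 | intermediate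
24 | 4-[(3R,4S,5R)-cyclopentenyl]-3-(TIPSO)buta-1,3-dien-1-one, ketene arm and ring cis on C3=C4 (dienylketene) | O=C=C/C(O[Si](C(C)C)(C(C)C)C(C)C)=C\C1=C[C@@H](c2ccc(O[Si](C)(C)C(C)(C)C)cc2)[C@H](c2cc(O[Si](C)(C)C(C)(C)C)cc(O[Si](C)(C)C(C)(C)C)c2)[C@H]1[C@@H](O[Si](C)(C)C(C)(C)C)c1ccc(O[Si](C)(C)C(C)(C)C)cc1 | intermediate
25 | keto tautomer of 26: 1,2,3,7a-tetrahydroinden-7-one (target numbering) with C7a–H, C7a undefined | O=C1C=C(O[Si](C(C)C)(C(C)C)C(C)C)C=C2C1[C@@H](c3ccc(O[Si](C)(C)C(C)(C)C)cc3)[C@H](c3cc(O[Si](C)(C)C(C)(C)C)cc(O[Si](C)(C)C(C)(C)C)c3)[C@H]2[C@@H](O[Si](C)(C)C(C)(C)C)c1ccc(O[Si](C)(C)C(C)(C)C)cc1 | intermediate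
26 | (1R,2S,3R)-2-[3,5-bis(TBSO)phenyl]-1-(4-TBSO-phenyl)-3-[(R)-(TBSO)(4-TBSO-phenyl)methyl]-5-(TIPSO)-2,3-dihydro-1H-inden-7-ol (target numbering) | Oc1cc(O[Si](C(C)C)(C(C)C)C(C)C)cc2c1[C@@H](c3ccc(O[Si](C)(C)C(C)(C)C)cc3)[C@H](c3cc(O[Si](C)(C)C(C)(C)C)cc(O[Si](C)(C)C(C)(C)C)c3)[C@H]2[C@@H](O[Si](C)(C)C(C)(C)C)c1ccc(O[Si](C)(C)C(C)(C)C)cc1 | intermediate
27 | (1R,2S,3R)-2-(3,5-dihydroxyphenyl)-3-[(R)-hydroxy(4-hydroxyphenyl)methyl]-1-(4-hydroxyphenyl)-2,3-dihydro-1H-indene-5,7-diol (target numbering) | Oc1ccc([C@@H]2c3c(O)cc(O)cc3[C@H]([C@@H](O)c3ccc(O)cc3)[C@H]2c2cc(O)cc(O)c2)cc1 | target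

**Count**

Total steps: 10. Longest linear sequence: 9 steps (1 → 2 → 10 → 11 → 12 → 16 → 18 → 21 → 26 → 27; steps 1 and 3–10).

**Steps most likely to fail**

Step 9. The ketene 22 is shielded by the C3t side chain and may add to 5 too slowly under irradiation. It could then dimerise or acylate the phenol already formed, and light absorbed by the five aryl silyl ethers or by cyclobutenone 23 could cause photodegradation. Fallback (light-free, stepwise generation of the same ketene): starting from 21, silver(I)-catalysed Wolff rearrangement in wet THF (PhCO2Ag, Et3N, THF/H2O) traps the ketene with water as 2-[(3R,4S,5R)-4-[3,5-bis(TBSO)phenyl]-3-(4-TBSO-phenyl)-5-[(R)-(TBSO)(4-TBSO-phenyl)methyl]cyclopent-1-en-1-yl]acetic acid F1. 1-Chloro-N,N,2-trimethylpropenylamine converts it under neutral conditions to the acid chloride F2. Slow addition of Et3N to F2 and excess 5 in toluene at rt regenerates ketene 22 by dehydrochlorination at low stationary concentration, and the ynol ether captures it. The route is rejoined at cyclobutenone 23, which is heated at 80 °C to 26 as in step 9.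

Step 3. The aldol may pass partly through a non-chelated transition state and give a syn/anti mixture at Cα; the Grignard reagent may add 1,2; or the aldolate may revert on warming. Fallback (boron aldol on the isolated enol ether): enolate 9 is silylated with Me3SiCl to the trimethylsilyl enol ether F3, which can be purified. MeLi in THF regenerates the regiodefined lithium enolate F4, and chlorodicyclohexylborane converts it to the dicyclohexylboron enolate F5. Addition of 7 at −78 °C through the tight boron chair should give the anti aldol, and hydrolytic work-up returns to 10.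

Step 5. The base may deprotonate the ring methine and expel the side-chain silyloxy group instead of the ring one, or may move the new double bond toward the ArB-bearing carbon. Fallback (aryl groups introduced in reverse order, so that only one β-silyloxy group is present at the elimination): 6 with Grignard reagent 14 (CuBr·SMe2 cat., THF, −78 °C) gives (3S,4R)-3-(4-TBSO-phenyl)-4-(TBSO)cyclopentan-1-one F6. DBU (CH2Cl2, 0 °C, short contact) gives (R)-4-(4-TBSO-phenyl)cyclopent-2-en-1-one F7. Conjugate addition of 8 and aldol trapping with 7 as in step 3 gives the all-trans aldol (2S,3S,4R)-3-[3,5-bis(TBSO)phenyl]-4-(4-TBSO-phenyl)-2-[(R)-hydroxy(4-TBSO-phenyl)methyl]cyclopentan-1-one F8. TBSOTf/2,6-lutidine gives its silyl ether F9. LDA (THF, −78 °C) removes a proton from the ring CH2, and Comins' reagent gives enol triflate 16, where the route is rejoined.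

**Further compounds**

F1 | step 9 | 2-[(3R,4S,5R)-4-[3,5-bis(TBSO)phenyl]-3-(4-TBSO-phenyl)-5-[(R)-(TBSO)(4-TBSO-phenyl)methyl]cyclopent-1-en-1-yl]acetic acid | OC(=O)CC1=C[C@@H](c2ccc(O[Si](C)(C)C(C)(C)C)cc2)[C@H](c2cc(O[Si](C)(C)C(C)(C)C)cc(O[Si](C)(C)C(C)(C)C)c2)[C@H]1[C@@H](O[Si](C)(C)C(C)(C)C)c1ccc(O[Si](C)(C)C(C)(C)C)cc1
F2 | step 9 | acid chloride of F1 | ClC(=O)CC1=C[C@@H](c2ccc(O[Si](C)(C)C(C)(C)C)cc2)[C@H](c2cc(O[Si](C)(C)C(C)(C)C)cc(O[Si](C)(C)C(C)(C)C)c2)[C@H]1[C@@H](O[Si](C)(C)C(C)(C)C)c1ccc(O[Si](C)(C)C(C)(C)C)cc1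
F3 | step 3 | (3S,4R)-3-[3,5-bis(TBSO)phenyl]-4-(TBSO)-1-(trimethylsilyloxy)cyclopent-1-ene | C[Si](C)(C)OC1=C[C@@H](c2cc(O[Si](C)(C)C(C)(C)C)cc(O[Si](C)(C)C(C)(C)C)c2)[C@H](O[Si](C)(C)C(C)(C)C)C1
F4 | step 3 | lithium enolate corresponding to F3 | [Li]OC1=C[C@@H](c2cc(O[Si](C)(C)C(C)(C)C)cc(O[Si](C)(C)C(C)(C)C)c2)[C@H](O[Si](C)(C)C(C)(C)C)C1
F5 | step 3 | dicyclohexylboron enolate corresponding to F3 | C1CCC(CC1)B(C1CCCCC1)OC1=C[C@@H](c2cc(O[Si](C)(C)C(C)(C)C)cc(O[Si](C)(C)C(C)(C)C)c2)[C@H](O[Si](C)(C)C(C)(C)C)C1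
F6 | step 5 | (3S,4R)-3-(4-TBSO-phenyl)-4-(TBSO)cyclopentan-1-one | O=C1C[C@@H](c2ccc(O[Si](C)(C)C(C)(C)C)cc2)[C@H](O[Si](C)(C)C(C)(C)C)C1
F7 | step 5 | (R)-4-(4-TBSO-phenyl)cyclopent-2-en-1-one | O=C1C=C[C@H](c2ccc(O[Si](C)(C)C(C)(C)C)cc2)C1
F8 | step 5 | (2S,3S,4R)-3-[3,5-bis(TBSO)phenyl]-4-(4-TBSO-phenyl)-2-[(R)-hydroxy(4-TBSO-phenyl)methyl]cyclopentan-1-one | O=C1C[C@@H](c2ccc(O[Si](C)(C)C(C)(C)C)cc2)[C@H](c2cc(O[Si](C)(C)C(C)(C)C)cc(O[Si](C)(C)C(C)(C)C)c2)[C@H]1[C@@H](O)c1ccc(O[Si](C)(C)C(C)(C)C)cc1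
F9 | step 5 | (2S,3S,4R)-3-[3,5-bis(TBSO)phenyl]-4-(4-TBSO-phenyl)-2-[(R)-(TBSO)(4-TBSO-phenyl)methyl]cyclopentan-1-one | O=C1C[C@@H](c2ccc(O[Si](C)(C)C(C)(C)C)cc2)[C@H](c2cc(O[Si](C)(C)C(C)(C)C)cc(O[Si](C)(C)C(C)(C)C)c2)[C@H]1[C@@H](O[Si](C)(C)C(C)(C)C)c1ccc(O[Si](C)(C)C(C)(C)C)cc1
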